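**Retrosynthetic overview**

1. Numbering: ring A (nine-membered) is C1(=C17H2)–C2–C3=C4–C5(CH3)(OH)–C6–C7–C8–C9, ring B (tetrahydrofuran) is C9–C10–O–C11–C8, C12 is the CH2O-stearoyl carbon, C13–C16 the dienyl chain. The strategy rests on the array C11–C8–C9–C1(=C17H2) of rings A and B: an exocyclic methylene on C1 allylic to the fusion carbon C9, which is bonded to C8 bearing the oxidised carbon C11. Read with C11 as a carboxyl, this is a γ,δ-unsaturated acid.
2. Key disconnection: the C8–C9 bond of ring A is made by a ring-contracting Ireland–Claisen rearrangement of an 11-membered lactone C11(=O)–O–C17H2–C1(=C9H–C10), which also sets C8 and C9 and turns C17 into the methylene.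
3. The lactone comes from a seco acid (Yamaguchi), assembled by a Z-selective Wittig reaction at C3=C4. The aldehyde (C4–C8, C11) comes from (S)-linalool by two ozonolyses and a one-carbon homologation. The phosphonium salt (C3, C2, C1, C9, C10, C17) comes from but-2-yne-1,4-diol by trans-hydroalumination/iodination, vinyl coupling and hydroboration.
4. After the key step the C11 acid becomes the dienyl ketone (C13–C16). Felkin–Anh addition of a hydroxymethyl anion equivalent (C12) sets C11, the primary alcohol is stearoylated, and ring B is closed last by the C11 hydroxyl displacing a C10 sulfonate.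
5. Ring order: 11-membered lactone (temporary, step 16), then ring A (step 17), then ring B (step 24).

Key step: step 17

Remark: (S)-(+)-linalool of high enantiomeric purity is taken as purchasable; its carbinol carbon becomes C5 and is never touched.
Remark: the two ozonides and the methyl enol ether are mixtures at a centre or double bond that the following operation destroys, so their SMILES carry no descriptor there.
Remark: relative to a lactone carrying a 4-methoxybenzyl ether at C10, the C10 oxygen is carried here as its tert-butyldimethylsilyl ether and the 4-methoxybenzyl group sits on O–C17, so that O–C17 can be freed oxidatively before lactonisation and no quinone oxidation is needed once the diene is present.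

**Route**

Step 1
Reactants: 1 (S)-linalool, (3S)-3,7-dimethylocta-1,6-dien-3-ol
Product: 2 triethyl{[(3S)-3,7-dimethylocta-1,6-dien-3-yl]oxy}silane
Conditions: Et3SiOTf, 2,6-lutidine, CH2Cl2, −78 → 0 °C
Reagents that add atoms: triethylsilyl trifluoromethanesulfonate, CC[Si](CC)(CC)OS(=O)(=O)C(F)(F)F
Why: Silylation of the hindered tertiary allylic alcohol needs the silyl triflate with a hindered pyridine base, and the future C5 stereocentre is not involved.

Step 2
Reactants: 2 triethyl{[(3S)-3,7-dimethylocta-1,6-dien-3-yl]oxy}silane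
Product: 4 (4S)-4-methyl-4-[(triethylsilyl)oxy]hex-5-enal, via ozonide 3 (not isolated)
Conditions: O3, CH2Cl2, −78 °C, Sudan Red 7B as end-point dye; then PPh3, −78 °C → rt
Reagents that add atoms: ozone, [O-][O+]=O
Why: Ozonolysis with reductive work-up; the electrophilic ozone should consume the electron-rich trisubstituted alkene well before the monosubstituted vinyl group shielded by the quaternary silyloxy carbon, the dye marking the end point, so that C8 appears as the aldehyde.

Step 3
Reactants: 4 (4S)-4-methyl-4-[(triethylsilyl)oxy]hex-5-enal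
Product: 5 (3S)-7-methoxy-3-methyl-3-[(triethylsilyl)oxy]hepta-1,6-diene (E/Z mixture)
Conditions: Ph3P(CH2OMe)Cl, KOC(CH3)3, THF, 0 °C; then 4, 0 °C → rt
Reagents that add atoms: (methoxymethyl)triphenylphosphonium chloride, COC[P+](c1ccccc1)(c1ccccc1)c1ccccc1.[Cl-]
Why: Wittig methoxymethylenation adds the one carbon that becomes C11, and the enol ether geometry is of no consequence because the next step destroys it.

Step 4
Reactants: 5 (3S)-7-methoxy-3-methyl-3-[(triethylsilyl)oxy]hepta-1,6-diene
Product: 6 (5S)-5-methyl-5-[(triethylsilyl)oxy]hept-6-enal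
Conditions: aq. HCl (0.2 M), THF, 0 °C, short contact time
Reagents that add atoms: water, O
Why: Acid-catalysed enol ether hydrolysis (C-protonation, oxocarbenium ion, hemiacetal) should be orders of magnitude faster at this acidity than cleavage of the hindered tertiary triethylsilyl ether.

Step 5
Reactants: 6 (5S)-5-methyl-5-[(triethylsilyl)oxy]hept-6-enal
Product: 7 (5S)-5-methyl-5-[(triethylsilyl)oxy]hept-6-enoic acid
Conditions: NaClO2, NaH2PO4, 2-methylbut-2-ene, tBuOH/H2O, 0 °C → rt
Reagents that add atoms: sodium chlorite NaClO2, [Na+].[O-]Cl=O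
Why: Pinnick oxidation converts the aldehyde into the C11 acid under buffered conditions, 2-methylbut-2-ene taking up the hypochlorous acid so that the vinyl group and the silyl ether are untouched.

Step 6
Reactants: 7 (5S)-5-methyl-5-[(triethylsilyl)oxy]hept-6-enoic acid
Product: 9 (5S)-5-methyl-6-oxo-5-[(triethylsilyl)oxy]hexanoic acid, via ozonide 8 (not isolated)
Conditions: O3, CH2Cl2, −78 °C; then PPh3, −78 °C → rt
Reagents that add atoms: ozone, [O-][O+]=O
Why: Ozonolysis of the only remaining alkene with reductive work-up unveils C4 as an α-silyloxy aldehyde without α-hydrogen, so C5 cannot epimerise.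

Step 7
Reactants: 10 but-2-yne-1,4-diol
Product: 11 4-[(4-methoxybenzyl)oxy]but-2-yn-1-ol
Conditions: 10 (4 equiv), NaH (1 equiv), THF/DMF, 0 °C; 4-methoxybenzyl chloride (1 equiv), Bu4NI (cat.), rt
Reagents that add atoms: 4-methoxybenzyl chloride, COc1ccc(CCl)cc1
Why: Williamson etherification, with the cheap symmetrical diol in excess so that monoalkylation dominates and the surplus diol is washed out with water.

Step 8
Reactants: 11 4-[(4-methoxybenzyl)oxy]but-2-yn-1-ol
Product: 13 (2Z)-3-iodo-4-[(4-methoxybenzyl)oxy]but-2-en-1-ol, via alkenylaluminate 12 (not isolated)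
Conditions: NaAlH2(OCH2CH2OMe)2, THF, 0 °C → rt; then I2, THF, −78 → 0 °C
Reagents that add atoms: iodine, II
Why: Hydroxyl-directed trans-hydroalumination of the propargylic alcohol delivers hydride to C9 and aluminium to C1 within a five-membered alkenylaluminate, and iodinolysis of the C–Al bond with retention gives the Z iodide in which iodine (later C2) is cis to C10, which fixes the E-C1=C9 geometry of the lactone.

Step 9
Reactants: 13 (2Z)-3-iodo-4-[(4-methoxybenzyl)oxy]but-2-en-1-ol
Product: 14 tert-butyl({(2Z)-3-iodo-4-[(4-methoxybenzyl)oxy]but-2-en-1-yl}oxy)dimethylsilane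
Conditions: tBuMe2SiCl, imidazole, CH2Cl2, 0 °C → rt
Reagents that add atoms: tert-butyldimethylsilyl chloride, CC(C)(C)[Si](C)(C)Cl
Why: Standard silylation of the primary allylic alcohol; the tert-butyldimethylsilyl ether at C10 should withstand every step up to the late fluoride treatment and is orthogonal to the 4-methoxybenzyl ether on O–C17.

Step 10
Reactants: 14 tert-butyl({(2Z)-3-iodo-4-[(4-methoxybenzyl)oxy]but-2-en-1-yl}oxy)dimethylsilane
Product: 15 tert-butyl({(2E)-3-{[(4-methoxybenzyl)oxy]methyl}penta-2,4-dien-1-yl}oxy)dimethylsilane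
Conditions: Bu3SnCH=CH2, Pd(PPh3)4 (5 mol %), CuI (10 mol %), DMF, 50 °C
Reagents that add atoms: tributyl(vinyl)stannane, CCCC[Sn](CCCC)(CCCC)C=C
Why: Stille coupling (oxidative addition of the alkenyl iodide to zerovalent palladium, copper-assisted transmetalation, reductive elimination) proceeds with retention of the alkene geometry and tolerates both ethers.

Step 11
Reactants: 15 tert-butyl({(2E)-3-{[(4-methoxybenzyl)oxy]methyl}penta-2,4-dien-1-yl}oxy)dimethylsilane
Product: 17 (3E)-5-[(tert-butyldimethylsilyl)oxy]-3-{[(4-methoxybenzyl)oxy]methyl}pent-3-en-1-ol, via alkylborane 16 (not isolated)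
Conditions: 9-borabicyclo[3.3.1]nonane (9-BBN), THF, 0 °C → rt; then NaOH (aq.), H2O2, 0 °C
Reagents that add atoms: hydrogen peroxide, OO
Why: Hydroboration–oxidation; the bulky dialkylborane should add only to the monosubstituted terminal alkene of the diene with boron on the terminal carbon, leaving the trisubstituted C1=C9 alkene, so that C3 becomes the primary alcohol.

Step 12
Reactants: 17 (3E)-5-[(tert-butyldimethylsilyl)oxy]-3-{[(4-methoxybenzyl)oxy]methyl}pent-3-en-1-ol
Product: 18 tert-butyl({(2E)-5-iodo-3-{[(4-methoxybenzyl)oxy]methyl}pent-2-en-1-yl}oxy)dimethylsilane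
Conditions: I2, PPh3, imidazole, CH2Cl2, 0 °C → rt
Reagents that add atoms: iodine, II
Why: Appel-type iodination (alkoxyphosphonium iodide, then SN2 by iodide) of the unhindered primary alcohol under buffered conditions that leave both ethers intact.

Step 13
Reactants: 18 tert-butyl({(2E)-5-iodo-3-{[(4-methoxybenzyl)oxy]methyl}pent-2-en-1-yl}oxy)dimethylsilane
Product: 19 {(3E)-5-[(tert-butyldimethylsilyl)oxy]-3-{[(4-methoxybenzyl)oxy]methyl}pent-3-en-1-yl}triphenylphosphonium iodide
Conditions: PPh3, MeCN, 80 °C
Reagents that add atoms: triphenylphosphine, c1ccc(cc1)P(c1ccccc1)c1ccccc1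
Why: SN2 quaternisation of triphenylphosphine by the primary iodide gives the salt of a non-stabilised ylide.

Step 14
Reactants: 19 {(3E)-5-[(tert-butyldimethylsilyl)oxy]-3-{[(4-methoxybenzyl)oxy]methyl}pent-3-en-1-yl}triphenylphosphonium iodide; 9 (5S)-5-methyl-6-oxo-5-[(triethylsilyl)oxy]hexanoic acid
Product: 21 (5S,6Z,9E)-11-[(tert-butyldimethylsilyl)oxy]-9-{[(4-methoxybenzyl)oxy]methyl}-5-methyl-5-[(triethylsilyl)oxy]undeca-6,9-dienoic acid, via ylide 20 (not isolated)
Conditions: 19, KN(SiMe3)2 (1 equiv), THF, −78 °C; then 9 pre-treated with KN(SiMe3)2 (1 equiv), −78 °C → rt; aq. HCl to pH 3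
Reagents that add atoms: none
Why: Wittig reaction of a non-stabilised ylide under lithium-free conditions closes the oxaphosphetane kinetically to the cis isomer and should give the Z-C3=C4 alkene; the hindered aldehyde has no α-hydrogen and its carboxyl group is masked as the potassium salt, so the base harms neither.

Step 15
Reactants: 21 (5S,6Z,9E)-11-[(tert-butyldimethylsilyl)oxy]-9-{[(4-methoxybenzyl)oxy]methyl}-5-methyl-5-[(triethylsilyl)oxy]undeca-6,9-dienoic acid
Product: 22 (5S,6Z,9E)-11-[(tert-butyldimethylsilyl)oxy]-9-(hydroxymethyl)-5-methyl-5-[(triethylsilyl)oxy]undeca-6,9-dienoic acid (seco acid)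
Conditions: DDQ, CH2Cl2/aq. phosphate buffer (pH 7), 0 °C
Reagents that add atoms: none
Why: Oxidative cleavage of the 4-methoxybenzyl ether by DDQ (benzylic hydride abstraction, hydrolysis of the oxocarbenium ion) frees the C17 hydroxyl, while silyl ethers, acid and the skipped diene should not be attacked in the cold buffered medium.

Step 16
Reactants: 22 seco acid
Product: 24 (6S,7Z,10E)-10-{2-[(tert-butyldimethylsilyl)oxy]ethylidene}-6-methyl-6-[(triethylsilyl)oxy]oxacycloundec-7-en-2-one (11-membered lactone, key-step precursor), via mixed anhydride 23 (not isolated)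
Conditions: 2,4,6-trichlorobenzoyl chloride, Et3N, THF, rt; then slow addition to DMAP, toluene, 80 °C, about 1 mM
Reagents that add atoms: none
Why: Yamaguchi macrolactonisation: DMAP is acylated by the mixed anhydride and the acylpyridinium ion is captured by the C17 hydroxyl at high dilution, which favours ring closure over oligomerisation; the tertiary C5 oxygen stays silylated, so the six-membered lactone cannot form.

Step 17
Reactants: 24 11-membered lactone
Product: 27 (1S,4S,5Z,9R)-9-{[(tert-butyldimethylsilyl)oxy]methyl}-4-methyl-8-methylidene-4-[(triethylsilyl)oxy]cyclonon-5-ene-1-carboxylic acid (ring A acid; route locants 5S,8S,9R), via silyl ketene acetal 25 (not isolated), via trimethylsilyl ester 26 (not isolated)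
Conditions: Me3SiCl, Et3N, THF, −78 °C, then LiN(iPr)2, −78 °C → rt; toluene, 80 °C; then aq. citric acid, THF, rt
Reagents that add atoms: none
Why: LiN(iPr)2 removes a C8 proton under kinetic control while Me3SiCl traps the enolate as ketene acetal 25 with C7 cis to the ring oxygen, and on warming the six atoms C8=C11–O–C17–C1=C9 undergo a concerted suprafacial [3,3] shift that forms C8–C9, breaks O–C17 and leaves C17 as the exocyclic methylene, after which hydrolysis of silyl ester 26 frees the C11 acid. The closest known reaction type is the Ireland–Claisen rearrangement in its ring-contracting form on macrocyclic allylic lactones. Ring A is closed transannularly: the C7–C6–C5–C4=C3–C2 tether already links C8 to C1, so the new sigma bond turns the 11-membered lactone into the nine-membered carbocycle (contraction by two ring atoms) through a six-membered pericyclic array bridged by that tether. C8 and C9 are set together: a chair-like array with C7 axial (dictated by the ketene acetal geometry) and C10 equatorial (dictated by the E-C1=C9 alkene) gives the anti pair that becomes the trans ring fusion, and C5 must choose between the two mirror-image chairs through the folded ring, by keeping its triethylsilyloxy group on the outer face, to give 8S,9R. The step needs enolisation at C8 only (the sole acidic site), a single ketene acetal geometry (enforced by the ring and by kinetic deprotonation), chair over boat, and face selection by C5; the last is the least secure, and release of medium-ring lactone strain is what should let the shift run below 100 °C.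

Step 18
Reactants: 27 ring A acid
Product: 28 N-methoxy-N-methylamide of 27 (Weinreb amide; 5S,8S,9R)
Conditions: MeNH(OMe)·HCl, EDC·HCl, HOBt (cat.), N-methylmorpholine, CH2Cl2, 0 °C → rt
Reagents that add atoms: N,O-dimethylhydroxylamine hydrochloride, CNOC.Cl
Why: Carbodiimide-mediated amide coupling gives the N-methoxy-N-methylamide under conditions too mild to epimerise C8.

Step 19
Reactants: 29 3-methylbut-2-enal
Product: 30 (1E)-1-iodo-4-methylpenta-1,3-diene
Conditions: CHI3, CrCl2, THF, 0 °C → rt, dark
Reagents that add atoms: iodoform, IC(I)I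
Why: Takai olefination: the geminal dichromium carbenoid formed from CHI3 and divalent chromium adds to the aldehyde and anti elimination gives the E alkenyl iodide, which carries C13–C16 with the trisubstituted alkene already in place.

Step 20
Reactants: 30 (1E)-1-iodo-4-methylpenta-1,3-diene; 28 Weinreb amide
Product: 32 (2E)-1-[ring A C8]-5-methylhexa-2,4-dien-1-one (dienyl ketone; C11 carbonyl on C8, C10–OSitBuMe2, C5–OSiEt3; 5S,8S,9R), via dienyllithium 31 (not isolated)
Conditions: 30, tBuLi (2 equiv), Et2O, −78 °C; then 28, THF, −78 → −20 °C; H2O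
Reagents that add atoms: none
Why: Iodine–lithium exchange proceeds with retention of the E geometry, and acylation of the alkenyllithium by the Weinreb amide stops at the chelated tetrahedral adduct, which releases the dienone only on work-up, so no second addition and no epimerisation at C8 should occur.

Step 21
Reactants: 32 dienyl ketone
Product: 34 C11,C12-diol (11R; tertiary C11–OH bearing the E dienyl group, primary C12–OH; C10–OSitBuMe2, C5–OSiEt3), via hydroxysilane 33 (not isolated)
Conditions: iPrOMe2SiCH2MgCl (from iPrOMe2SiCH2Cl, Mg, THF), CeCl3, THF, −78 → 0 °C; then KF, KHCO3, H2O2 (30 %), THF/MeOH, rt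
Reagents that add atoms: (chloromethyl)(isopropoxy)dimethylsilane (used as its Grignard reagent), CC(C)O[Si](C)(C)CCl; hydrogen peroxide, OO
Why: Nucleophilic hydroxymethylation followed by Tamao oxidation: the organocerium reagent should add 1,2 to the dienone under Felkin–Anh control from C8 (the branched ring carbon C9 anti to the incoming nucleophile, attack past H8), which places C12 on the face that gives 11R, and the C–Si bond is then oxidised to C–OH by peroxide and fluoride under weakly basic conditions that leave alkenes and silyl ethers alone.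

Step 22
Reactants: 34 C11,C12-diol
Product: 35 C12 stearate of 34 (tertiary C11–OH free; 5S,8S,9R,11R)
Conditions: stearoyl chloride (1.1 equiv), pyridine, DMAP (cat.), CH2Cl2, −20 → 0 °C
Reagents that add atoms: stearoyl chloride, CCCCCCCCCCCCCCCCCC(=O)Cl
Why: Acylation with an acid chloride and pyridine should reach only the primary C12 hydroxyl, the tertiary C11 hydroxyl being inert at this temperature.

Step 23
Reactants: 35 C12 stearate
Product: 36 triol stearate (free C5–OH, C10–OH and C11–OH; C12–O-stearoyl)
Conditions: Bu4NF, AcOH (1:1), THF, rt → 40 °C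
Reagents that add atoms: none
Why: Fluoride-induced cleavage of both silyl ethers, buffered with acetic acid so that the stearate neither hydrolyses nor migrates and the acid-labile tertiary dienyl carbinol is not ionised.

Step 24
Reactants: 36 triol stearate
Product: 38 CNP0274030.1 (target), via tosylate 37 (not isolated)
Conditions: TsCl (1.3 equiv), pyridine, DMAP (cat.), 0 °C → 45 °C
Reagents that add atoms: none
Why: Selective sulfonylation of the only primary hydroxyl followed by intramolecular Williamson-type displacement (5-exo-tet) by the tertiary C11 hydroxyl closes ring B; substitution takes place at the primary carbon C10, so C11, C8 and C9 keep their configuration, and the tertiary C5 hydroxyl cannot be sulfonylated under these conditions.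

**Compound list**

1 | (S)-linalool, (3S)-3,7-dimethylocta-1,6-dien-3-ol | C=C[C@@](C)(O)CCC=C(C)C | starting material
2 | triethyl{[(3S)-3,7-dimethylocta-1,6-dien-3-yl]oxy}silane | C=C[C@@](C)(O[Si](CC)(CC)CC)CCC=C(C)C | intermediate
3 | secondary ozonide (3,3-dimethyl-1,2,4-trioxolane) of the trisubstituted alkene of 2 | C=C[C@@](C)(O[Si](CC)(CC)CC)CCC1OOC(C)(C)O1 | intermediate (not isolated)
4 | (4S)-4-methyl-4-[(triethylsilyl)oxy]hex-5-enal | C=C[C@@](C)(O[Si](CC)(CC)CC)CCC=O | intermediate
5 | (3S)-7-methoxy-3-methyl-3-[(triethylsilyl)oxy]hepta-1,6-diene (E/Z mixture) | C=C[C@@](C)(O[Si](CC)(CC)CC)CCC=COC | intermediate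
6 | (5S)-5-methyl-5-[(triethylsilyl)oxy]hept-6-enal | C=C[C@@](C)(O[Si](CC)(CC)CC)CCCC=O | intermediate
7 | (5S)-5-methyl-5-[(triethylsilyl)oxy]hept-6-enoic acid | C=C[C@@](C)(O[Si](CC)(CC)CC)CCCC(=O)O | intermediate
8 | secondary ozonide (1,2,4-trioxolane) of the vinyl group of 7 | OC(=O)CCC[C@](C)(O[Si](CC)(CC)CC)C1OCOO1 | intermediate (not isolated)
9 | (5S)-5-methyl-6-oxo-5-[(triethylsilyl)oxy]hexanoic acid | OC(=O)CCC[C@](C)(O[Si](CC)(CC)CC)C=O | intermediate
10 | but-2-yne-1,4-diol | OCC#CCO | starting material
11 | 4-[(4-methoxybenzyl)oxy]but-2-yn-1-ol | OCC#CCOCc1ccc(OC)cc1 | intermediate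
12 | sodium alkenylaluminate (five-membered O–Al–C1 chelate, H on C9, two 2-methoxyethoxy ligands) | COCCO[Al-]1(OCCOC)OCC=C1COCc2ccc(OC)cc2.[Na+] | intermediate (not isolated)
13 | (2Z)-3-iodo-4-[(4-methoxybenzyl)oxy]but-2-en-1-ol | OC/C=C(\I)COCc1ccc(OC)cc1 | intermediate
14 | tert-butyl({(2Z)-3-iodo-4-[(4-methoxybenzyl)oxy]but-2-en-1-yl}oxy)dimethylsilane | CC(C)(C)[Si](C)(C)OC/C=C(\I)COCc1ccc(OC)cc1 | intermediate
15 | tert-butyl({(2E)-3-{[(4-methoxybenzyl)oxy]methyl}penta-2,4-dien-1-yl}oxy)dimethylsilane | CC(C)(C)[Si](C)(C)OC/C=C(\C=C)COCc1ccc(OC)cc1 | intermediate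
16 | B-alkyl-9-borabicyclo[3.3.1]nonane from 15 (boron on C3) | CC(C)(C)[Si](C)(C)OC/C=C(\CCB1C2CCCC1CCC2)COCc1ccc(OC)cc1 | intermediate (not isolated)
17 | (3E)-5-[(tert-butyldimethylsilyl)oxy]-3-{[(4-methoxybenzyl)oxy]methyl}pent-3-en-1-ol | CC(C)(C)[Si](C)(C)OC/C=C(\CCO)COCc1ccc(OC)cc1 | intermediate
18 | tert-butyl({(2E)-5-iodo-3-{[(4-methoxybenzyl)oxy]methyl}pent-2-en-1-yl}oxy)dimethylsilane | CC(C)(C)[Si](C)(C)OC/C=C(\CCI)COCc1ccc(OC)cc1 | intermediate
19 | {(3E)-5-[(tert-butyldimethylsilyl)oxy]-3-{[(4-methoxybenzyl)oxy]methyl}pent-3-en-1-yl}triphenylphosphonium iodide | CC(C)(C)[Si](C)(C)OC/C=C(\CC[P+](c1ccccc1)(c1ccccc1)c1ccccc1)COCc1ccc(OC)cc1.[I-] | intermediate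
20 | phosphorus ylide of 19 (carbanion at C3) | CC(C)(C)[Si](C)(C)OC/C=C(\CC=P(c1ccccc1)(c1ccccc1)c1ccccc1)COCc1ccc(OC)cc1 | intermediate (not isolated)
21 | (5S,6Z,9E)-11-[(tert-butyldimethylsilyl)oxy]-9-{[(4-methoxybenzyl)oxy]methyl}-5-methyl-5-[(triethylsilyl)oxy]undeca-6,9-dienoic acid | OC(=O)CCC[C@](C)(O[Si](CC)(CC)CC)/C=C\C/C(=C\CO[Si](C)(C)C(C)(C)C)COCc1ccc(OC)cc1 | intermediate
22 | (5S,6Z,9E)-11-[(tert-butyldimethylsilyl)oxy]-9-(hydroxymethyl)-5-methyl-5-[(triethylsilyl)oxy]undeca-6,9-dienoic acid (seco acid) | OC(=O)CCC[C@](C)(O[Si](CC)(CC)CC)/C=C\C/C(=C\CO[Si](C)(C)C(C)(C)C)CO | intermediate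
23 | mixed anhydride of 22 and 2,4,6-trichlorobenzoic acid | O=C(OC(=O)c1c(Cl)cc(Cl)cc1Cl)CCC[C@](C)(O[Si](CC)(CC)CC)/C=C\C/C(=C\CO[Si](C)(C)C(C)(C)C)CO | intermediate (not isolated)
24 | (6S,7Z,10E)-10-{2-[(tert-butyldimethylsilyl)oxy]ethylidene}-6-methyl-6-[(triethylsilyl)oxy]oxacycloundec-7-en-2-one (11-membered lactone, key-step precursor) | O=C1CCC[C@](C)(O[Si](CC)(CC)CC)/C=C\C/C(=C\CO[Si](C)(C)C(C)(C)C)CO1 | intermediate
25 | trimethylsilyl ketene acetal of 24 (C8=C11, C7 cis to the ring oxygen) | C[Si](C)(C)O/C1=C/CC[C@](C)(O[Si](CC)(CC)CC)/C=C\C/C(=C\CO[Si](C)(C)C(C)(C)C)CO1 | intermediate (not isolated)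
26 | trimethylsilyl ester of 27 | C=C1C/C=C\[C@@](C)(O[Si](CC)(CC)CC)CC[C@H](C(=O)O[Si](C)(C)C)[C@H]1CO[Si](C)(C)C(C)(C)C | intermediate (not isolated)
27 | (1S,4S,5Z,9R)-9-{[(tert-butyldimethylsilyl)oxy]methyl}-4-methyl-8-methylidene-4-[(triethylsilyl)oxy]cyclonon-5-ene-1-carboxylic acid (ring A acid, key-step product) | C=C1C/C=C\[C@@](C)(O[Si](CC)(CC)CC)CC[C@H](C(=O)O)[C@H]1CO[Si](C)(C)C(C)(C)C | intermediate
28 | N-methoxy-N-methylamide of 27 | C=C1C/C=C\[C@@](C)(O[Si](CC)(CC)CC)CC[C@H](C(=O)N(C)OC)[C@H]1CO[Si](C)(C)C(C)(C)C | intermediate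
29 | 3-methylbut-2-enal | CC(C)=CC=O | starting material
30 | (1E)-1-iodo-4-methylpenta-1,3-diene | CC(C)=C/C=C/I | intermediate
31 | (1E)-(4-methylpenta-1,3-dien-1-yl)lithium | [Li]/C=C/C=C(C)C | intermediate (not isolated)
32 | dienyl ketone: ring A with C8–C(=O)–CH=CH–CH=C(CH3)2 (E), C10–OSitBuMe2, C5–OSiEt3 (5S,8S,9R) | C=C1C/C=C\[C@@](C)(O[Si](CC)(CC)CC)CC[C@H](C(=O)/C=C/C=C(C)C)[C@H]1CO[Si](C)(C)C(C)(C)C | intermediate
33 | β-hydroxysilane: tertiary C11–OH with CH2SiMe2(OiPr) as C12 (11R) | C=C1C/C=C\[C@@](C)(O[Si](CC)(CC)CC)CC[C@H]([C@](O)(/C=C/C=C(C)C)C[Si](C)(C)OC(C)C)[C@H]1CO[Si](C)(C)C(C)(C)C | intermediate (not isolated)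
34 | C11,C12-diol (5S,8S,9R,11R), C10–OSitBuMe2, C5–OSiEt3 | C=C1C/C=C\[C@@](C)(O[Si](CC)(CC)CC)CC[C@H]([C@](O)(/C=C/C=C(C)C)CO)[C@H]1CO[Si](C)(C)C(C)(C)C | intermediate
35 | C12 stearate of 34 | C=C1C/C=C\[C@@](C)(O[Si](CC)(CC)CC)CC[C@H]([C@](O)(/C=C/C=C(C)C)COC(=O)CCCCCCCCCCCCCCCCC)[C@H]1CO[Si](C)(C)C(C)(C)C | intermediate
36 | triol stearate (free C5–OH, C10–OH, C11–OH; C12–O-stearoyl) | C=C1C/C=C\[C@@](C)(O)CC[C@H]([C@](O)(/C=C/C=C(C)C)COC(=O)CCCCCCCCCCCCCCCCC)[C@H]1CO | intermediate
37 | C10 4-methylbenzenesulfonate of 36 | C=C1C/C=C\[C@@](C)(O)CC[C@H]([C@](O)(/C=C/C=C(C)C)COC(=O)CCCCCCCCCCCCCCCCC)[C@H]1COS(=O)(=O)c1ccc(C)cc1 | intermediate (not isolated)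
38 | CNP0274030.1 (5S,8S,9R,11R; rings A and B trans-fused, C12 stearate, free C5–OH) | C=C1C/C=C\[C@@](C)(O)CC[C@H]2[C@H]1CO[C@@]2(/C=C/C=C(C)C)COC(=O)CCCCCCCCCCCCCCCCC | target

**Step count and risks**

Total step count: 24. Longest linear sequence: 17 steps (steps 7–18 and 20–24, from but-2-yne-1,4-diol).

Steps most likely to fail:

Step 17 (key step). The remote C5 centre may relay its sense poorly through the folded 11-membered ring, so that both mirror-image chair arrays are used and the 8S,9R and 8R,9S acids form together; a boat array would add the cis pair. The fallback sets out from lactone 24 and comes back at acid 27. The silicon ketene acetal is replaced by a boron one carrying a C2-symmetric ligand, so that the reagent and not C5 chooses the face (enantioselective boron-enolate Claisen rearrangement). (R,R)-N,N'-Bis{[3,5-bis(trifluoromethyl)phenyl]sulfonyl}-1,2-diphenylethane-1,2-diamine and BBr3 give in the flask the bromoborane (4R,5R)-2-bromo-1,3-bis{[3,5-bis(trifluoromethyl)phenyl]sulfonyl}-4,5-diphenyl-1,3,2-diazaborolidine F1. With iPr2NEt in CH2Cl2 at −78 °C it should enolise 24 to the boron ketene acetal F2, which should rearrange at −20 °C through the same six-atom array to the acyloxyborane F3. Aqueous work-up hydrolyses F3 to 27 and returns the bis-sulfonamide. The enantiomeric ligand is taken instead if it proves to be the matched partner.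

Step 21. The nucleophile may attack the other face of the C11 carbonyl (if C7 and not C9 acts as the large group at C8), giving the C11 epimer, or it may add in a conjugate sense to the dienone. The fallback sets out from Weinreb amide 28 and comes back at diol 34. The order of the two additions at C11 is inverted, so that the same facial preference now delivers the needed epimer and the first nucleophile never meets a dienone. Tributyl{[(4-methoxybenzyl)oxy]methyl}stannane F4 (from (tributylstannyl)methanol, NaH and 4-methoxybenzyl chloride) is transmetalated with nBuLi in THF at −78 °C to {[(4-methoxybenzyl)oxy]methyl}lithium F5, which is acylated by 28 to give the alkoxymethyl ketone F6. Dienyllithium 31 (from 30 as in step 20) then adds to F6 to give the tertiary carbinol 4-methoxybenzyl ether F7. DDQ in buffered CH2Cl2 at 0 °C removes the 4-methoxybenzyl group and gives 34. That oxidation takes place next to the diene and would have to be run cold and stopped early.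

Step 16. Intermolecular acylation (dimer and oligomer formation) may outrun closure of the strained 11-membered ring. The fallback sets out from seco acid 22 and comes back at lactone 24. In a Mitsunobu lactonisation, 22 is added slowly to PPh3 and diisopropyl azodicarboxylate in toluene at high dilution. This activates the primary allylic C17 hydroxyl instead of the acid, so the ring closes by SN2 attack of the carboxylate at C17 rather than by acyl transfer. This fallback makes no new compound (F0).

Further compounds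
F0 | step 16 | none | none
F1 | step 17 | (4R,5R)-2-bromo-1,3-bis{[3,5-bis(trifluoromethyl)phenyl]sulfonyl}-4,5-diphenyl-1,3,2-diazaborolidine | BrB1N(S(=O)(=O)c2cc(C(F)(F)F)cc(C(F)(F)F)c2)[C@H](c2ccccc2)[C@@H](c2ccccc2)N1S(=O)(=O)c1cc(C(F)(F)F)cc(C(F)(F)F)c1
F2 | step 17 | boron ketene acetal of 24 (O–B bound to the (R,R)-diazaborolidine, C7 cis to the ring oxygen) | O=S(=O)(c1cc(C(F)(F)F)cc(C(F)(F)F)c1)N1B(O/C2=C/CC[C@](C)(O[Si](CC)(CC)CC)/C=C\C/C(=C\CO[Si](C)(C)C(C)(C)C)CO2)N(S(=O)(=O)c2cc(C(F)(F)F)cc(C(F)(F)F)c2)[C@H](c2ccccc2)[C@H]1c1ccccc1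
F3 | step 17 | acyloxyborane of 27 (carboxylate O–B bound to the (R,R)-diazaborolidine) | C=C1C/C=C\[C@@](C)(O[Si](CC)(CC)CC)CC[C@H](C(=O)OB2N(S(=O)(=O)c3cc(C(F)(F)F)cc(C(F)(F)F)c3)[C@H](c3ccccc3)[C@@H](c3ccccc3)N2S(=O)(=O)c2cc(C(F)(F)F)cc(C(F)(F)F)c2)[C@H]1CO[Si](C)(C)C(C)(C)C
F4 | step 21 | tributyl{[(4-methoxybenzyl)oxy]methyl}stannane | CCCC[Sn](CCCC)(CCCC)COCc1ccc(OC)cc1
F5 | step 21 | {[(4-methoxybenzyl)oxy]methyl}lithium | [Li]COCc1ccc(OC)cc1
F6 | step 21 | alkoxymethyl ketone: ring A with C8–C(=O)–CH2O-(4-methoxybenzyl), C10–OSitBuMe2, C5–OSiEt3 (5S,8S,9R) | C=C1C/C=C\[C@@](C)(O[Si](CC)(CC)CC)CC[C@H](C(=O)COCc2ccc(OC)cc2)[C@H]1CO[Si](C)(C)C(C)(C)C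
F7 | step 21 | tertiary carbinol, C12 4-methoxybenzyl ether of 34 (11R) | C=C1C/C=C\[C@@](C)(O[Si](CC)(CC)CC)CC[C@H]([C@](O)(/C=C/C=C(C)C)COCc2ccc(OC)cc2)[C@H]1CO[Si](C)(C)C(C)(C)C
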